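The constants are those of an exercise, and the outcome is calculated.

starting complex 0.58 M (in portions, 2); incoming ligand 0.551 M; time 3.0 d; the portions of starting complex follow each other after 8.0 h, the first at the start

- why nothing more happens at 3.0 d, or that something still does (it is still moving / forward and back rates have come level / all of the starting complex has reacted / the incoming ligand has run out first)
- the complex with one exchanged standing at 3.0 d, as a percentage of the starting complex charged

- the reaction counts as stopped when no species that holds the starting complex changes by six tenths of a point or more over the second half of the time
- run time (flask): 3.0 d

    starting complex + incoming ligand → leaving ligand + complex with one exchanged (k1 = 0.089 M⁻¹ h⁻¹)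
    complex with one exchanged + incoming ligand → leaving ligand + complex with two exchanged (k2 = 0.30 M⁻¹ h⁻¹)
    complex with one exchanged ⇌ isomer of the product (K3 = 2.5, k3 = 0.065 h⁻¹)
    complex with one exchanged → over-reaction product (k4 = 1.5 × 10⁻⁴ h⁻¹)
    starting complex ⇌ dormant form (K5 = 1.4, k5 = 0.17 h⁻¹)

- The complex with one exchanged is the middle link of a chain, and you want to know what stands of it at 3.0 d.
- Treat the pool (starting complex plus dormant form) as one object, since its relaxation half-life 0.0991 d is shorter than the half-life 0.59 d of starting complex by step 1 alone, as charged; the pool is then 0.417 starting complex.
- Treat the pair (complex with one exchanged plus isomer of the product) the same way, as an assumption, which makes it 0.286 complex with one exchanged. Its relaxation half-life 0.317 d is longer than the half-life 0.17 d of complex with one exchanged by step 2 alone, as charged, so the pair can lag its equilibrium while the ligand is high, and I expect the reckoned complex to come out on the high side.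
- Both ligand steps run on the same clock, the time integral of c(incoming ligand), so that clock cancels. What remains is the pair's effective constant over the pool's, 2.31, the selectivity factor s.
- Let x be the pool as a fraction of the charge. Early the pair is about 1 − x, late it trails at x/(s − 1), and the curve joining both ends is (x − x^s)/(s − 1).
- The curve peaks at a pair of 22.8% with the pool at 52.8%, which makes 6.53% complex with one exchanged.
- The weak link on the clock is the time to get there: at the charged ligand concentration it is 31.3 h, but the ligand falls.
- Reforged, the ligand balance leaves 0.136 M at the peak, and the logarithmic mean 0.296 M gives 2.42 d, earlier than the end of the run.
- At that rate the starting complex still falls by about 4 percentage points over the second half, to be held against the threshold of the stop rule stated above. I commit to "still moving" and 6.53%.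
- The forecast says it is still moving and 6.5%, range 5.3% to 7.8%, with the pair said to be “near its flat maximum”.
- The simulation gives it is still moving and 5.31%.

- In this flask the pool stands at 52.3%, so the curve with s gives 6.52% complex with one exchanged, and the simulated value is 0.814 of that. In the neighbour flask with 1.4 M of starting complex, the incoming ligand is down to 1.2% of its charge and the pool stands at 73.4%. The same s gives 5.33% there, and that flask holds 4.26%, which is 0.799 of the reckoned value.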